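**Retrosynthetic overview**
1. The furan ring closes last. Sonogashira coupling and 5-endo-dig O-cyclisation join terminal enyne 14 to 2,4-dihydroxy-5-iodoacetophenone 16.
2. Enyne 14 comes from E-enal 12 by C1 homologation. Enal 12 comes from (R)-2-arylpropanoate 10 by half-reduction and an E-selective stabilised Wittig reaction.
3. The aryl–C* bond comes from SN2 displacement (inversion) of the triflate of methyl (R)-lactate by a diarylcuprate. The only stereocentre is bought with the lactate.
4. The key step closes the 2H-pyran ring by oxa-6π electrocyclisation of a vinyl o-quinone methide made from 4-bromo-3-methoxyphenol and prenal.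
5. Ring order: chromene pyran ring first (step 1), benzofuran furan ring last (step 7).

Assumption: methyl (R)-lactate (D-lactate ester), 4-bromo-3-methoxyphenol, 3-methylbut-2-enal, 2,4-dihydroxyacetophenone and all named reagents are taken as catalogue items.

**Step 1**
Reactants: 1 4-bromo-3-methoxyphenol; 2 3-methylbut-2-enal
Product: 5 6-bromo-7-methoxy-2,2-dimethyl-2H-chromene, via benzodioxaborin 3 (not isolated), via o-quinone methide 4 (not isolated)
Conditions: PhB(OH)2 (1.0 equiv), AcOH, toluene, reflux (Dean–Stark), 16 h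
Reagents that add atoms: none
Why: Boronate-templated ortho-hydroxyalkylation occurs at the open position para to OMe (the other ortho site is flanked by OH and OMe) to give 3, whose thermal cycloreversion releases (Z)-vinyl o-quinone methide 4, which closes by oxa-6π electrocyclisation to the chromene without forming a stereocentre.

**Step 2**
Reactants: 6 methyl (R)-lactate
Product: 7 methyl (2R)-2-[(trifluoromethanesulfonyl)oxy]propanoate
Conditions: Tf2O (1.1 equiv), 2,6-lutidine (1.15 equiv), CH2Cl2, −78 → 0 °C; short silica plug, used at once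
Reagents that add atoms: trifluoromethanesulfonic anhydride, O=S(=O)(OS(=O)(=O)C(F)(F)F)C(F)(F)F
Why: O-sulfonylation touches only the O–H bond, so the bought (R) centre is retained while it becomes a very good SN2 leaving group.

**Step 3**
Reactants: 5 6-bromo-7-methoxy-2,2-dimethyl-2H-chromene (2.1 equiv); 7 methyl (2R)-2-[(trifluoromethanesulfonyl)oxy]propanoate (1.0 equiv)
Product: 10 methyl (2R)-2-(7-methoxy-2,2-dimethyl-2H-chromen-6-yl)propanoate, via aryllithium 8 (not isolated), via diarylcuprate 9 (not isolated)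
Conditions: 5, n-BuLi, THF/Et2O, −78 °C; CuI (1.05 equiv), −78 → −40 °C; then 7, −78 → −20 °C; aq NH4Cl/NH3
Reagents that add atoms: none
Why: After Br/Li exchange, the Gilman cuprate displaces the α-triflyloxy ester by SN2-type oxidative addition and reductive elimination with inversion (as Ph2CuLi does with secondary sulfonates and R2CuLi with α-sulfonyloxy esters), so the lactate centre sets the aryl-bearing centre, and the descriptor stays R only because the CIP ranks change.

**Step 4**
Reactants: 10 methyl (2R)-2-(7-methoxy-2,2-dimethyl-2H-chromen-6-yl)propanoate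
Product: 12 (2E,4S)-4-(7-methoxy-2,2-dimethyl-2H-chromen-6-yl)-2-methylpent-2-enal, via aldehyde 11 (not isolated)
Conditions: DIBAL-H (1.05 equiv), CH2Cl2, −78 °C, 1 h; then Ph3P=C(Me)CHO (2 equiv), −78 → 40 °C, 12 h; aq Rochelle salt
Reagents that add atoms: 2-(triphenylphosphoranylidene)propanal, CC(C=O)=P(c1ccccc1)(c1ccccc1)c1ccccc1
Why: Reduction stops at the aluminium hemiacetal at −78 °C, and the aldehyde released on warming is trapped in situ by the stabilised ylide (E-selective Wittig olefination), so the configurationally labile α-aryl aldehyde is never isolated, chromatographed or exposed to strong base and the stereocentre is carried through.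

**Step 5**
Reactants: 12 (2E,4S)-4-(7-methoxy-2,2-dimethyl-2H-chromen-6-yl)-2-methylpent-2-enal
Product: 14 7-methoxy-2,2-dimethyl-6-[(2S,3E)-4-methylhex-3-en-5-yn-2-yl]-2H-chromene, via diazoalkene 13 (not isolated)
Conditions: TMSCHN2 (1.3 equiv), LDA (1.25 equiv), THF, −78 °C, 30 min; then 12, −78 → 0 °C
Reagents that add atoms: (trimethylsilyl)diazomethane, C[Si](C)(C)C=[N+]=[N-]
Why: In this Colvin rearrangement the lithiated diazomethane adds 1,2 to the enal at −78 °C, Peterson-type loss of Me3SiOLi gives 13, and N2 loss plus a 1,2-H shift gives the terminal alkyne without touching the E-alkene or the stereocentre, while avoiding the K2CO3/MeOH medium that adds methanol to enals.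

**Step 6**
Reactants: 15 2,4-dihydroxyacetophenone
Product: 16 1-(2,4-dihydroxy-5-iodophenyl)ethan-1-one
Conditions: ICl (1.0 equiv), AcOH, rt
Reagents that add atoms: iodine monochloride, ClI
Why: Electrophilic aromatic iodination under acidic conditions goes to C5 (ortho to the 4-OH, para to the 2-OH) and not to the crowded C3 between the two hydroxyls.

**Step 7**
Reactants: 14 7-methoxy-2,2-dimethyl-6-[(2S,3E)-4-methylhex-3-en-5-yn-2-yl]-2H-chromene; 16 1-(2,4-dihydroxy-5-iodophenyl)ethan-1-one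
Product: 18 1-{6-hydroxy-2-[(2E,4S)-4-(7-methoxy-2,2-dimethyl-2H-chromen-6-yl)pent-2-en-2-yl]-1-benzofuran-5-yl}ethan-1-one, via alkynylphenol 17 (not isolated)
Conditions: PdCl2(PPh3)2 (5 mol %), CuI (10 mol %), Et3N (4 equiv), DMF, 60 °C, argon
Reagents that add atoms: none
Why: Sonogashira coupling is followed in the same pot by metal-promoted 5-endo-dig hydroalkoxylation by the acidic 4-OH (para to acetyl), while the chelated 2-OH is not ortho to the alkyne and the amine base cannot deprotonate the allylic-benzylic stereocentre.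

**Compound list**
1 | 4-bromo-3-methoxyphenol | COc1cc(O)ccc1Br | starting material
2 | 3-methylbut-2-enal (prenal) | CC(C)=CC=O | starting material
3 | 6-bromo-7-methoxy-4-(2-methylprop-1-en-1-yl)-2-phenyl-4H-1,3,2-benzodioxaborinine (racemic, not isolated) | COc1cc2OB(c3ccccc3)OC(C=C(C)C)c2cc1Br | intermediate
4 | (6Z)-4-bromo-3-methoxy-6-(3-methylbut-2-en-1-ylidene)cyclohexa-2,4-dien-1-one (o-quinone methide, not isolated) | COC1=CC(=O)/C(=C\C=C(C)C)C=C1Br | intermediate
5 | 6-bromo-7-methoxy-2,2-dimethyl-2H-chromene | COc1cc2OC(C)(C)C=Cc2cc1Br | intermediate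
6 | methyl (R)-lactate | C[C@@H](O)C(=O)OC | starting material
7 | methyl (2R)-2-[(trifluoromethanesulfonyl)oxy]propanoate | C[C@@H](OS(=O)(=O)C(F)(F)F)C(=O)OC | intermediate
8 | (7-methoxy-2,2-dimethyl-2H-chromen-6-yl)lithium (not isolated) | [Li]c1cc2C=CC(C)(C)Oc2cc1OC | intermediate
9 | lithium bis(7-methoxy-2,2-dimethyl-2H-chromen-6-yl)cuprate (not isolated) | [Li+].COc1cc2OC(C)(C)C=Cc2cc1[Cu-]c1cc2C=CC(C)(C)Oc2cc1OC | intermediate
10 | methyl (2R)-2-(7-methoxy-2,2-dimethyl-2H-chromen-6-yl)propanoate | C[C@H](c1cc2C=CC(C)(C)Oc2cc1OC)C(=O)OC | intermediate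
11 | (2R)-2-(7-methoxy-2,2-dimethyl-2H-chromen-6-yl)propanal (not isolated) | C[C@H](c1cc2C=CC(C)(C)Oc2cc1OC)C=O | intermediate
12 | (2E,4S)-4-(7-methoxy-2,2-dimethyl-2H-chromen-6-yl)-2-methylpent-2-enal | C[C@H](c1cc2C=CC(C)(C)Oc2cc1OC)/C=C(\C)C=O | intermediate
13 | 6-[(2S,3E)-6-diazo-4-methylhexa-3,5-dien-2-yl]-7-methoxy-2,2-dimethyl-2H-chromene (diazoalkene, not isolated) | C[C@H](c1cc2C=CC(C)(C)Oc2cc1OC)/C=C(\C)C=C=[N+]=[N-] | intermediate
14 | 7-methoxy-2,2-dimethyl-6-[(2S,3E)-4-methylhex-3-en-5-yn-2-yl]-2H-chromene | C[C@H](c1cc2C=CC(C)(C)Oc2cc1OC)/C=C(\C)C#C | intermediate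
15 | 2,4-dihydroxyacetophenone | CC(=O)c1ccc(O)cc1O | starting material
16 | 1-(2,4-dihydroxy-5-iodophenyl)ethan-1-one | CC(=O)c1cc(I)c(O)cc1O | intermediate
17 | 1-{2,4-dihydroxy-5-[(3E,5S)-5-(7-methoxy-2,2-dimethyl-2H-chromen-6-yl)-3-methylhex-3-en-1-yn-1-yl]phenyl}ethan-1-one (not isolated) | C[C@H](c1cc2C=CC(C)(C)Oc2cc1OC)/C=C(\C)C#Cc1cc(C(C)=O)c(O)cc1O | intermediate
18 | 1-{6-hydroxy-2-[(2E,4S)-4-(7-methoxy-2,2-dimethyl-2H-chromen-6-yl)pent-2-en-2-yl]-1-benzofuran-5-yl}ethan-1-one | COc1cc2c(cc1[C@@H](C)/C=C(\C)c1cc3cc(C(C)=O)c(O)cc3o1)C=CC(C)(C)O2 | target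

**Step count**
Total steps: 7. Longest linear sequence: 5 (steps 1, 3, 4, 5, 7 from compound 1). The sequence from compound 6 through steps 2, 3, 4, 5, 7 has the same length.

**Steps most likely to fail**

The most exposed step is step 3. An ortho-substituted diarylcuprate may reduce the α-triflyloxy ester to the propanoate, react sluggishly, or erode the ee. The fallback sets out from 5 (as its cuprate 9) and comes back at 18.
- Cuprate 9 opens commercial (R)-β-butyrolactone (C[C@@H]1CC(=O)O1) at the alkyl C–O bond with inversion (THF/Me2S, −30 → 0 °C). This gives (3S)-3-(7-methoxy-2,2-dimethyl-2H-chromen-6-yl)butanoic acid F1.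
- MeLi (2.2 equiv, Et2O, 0 °C) converts it into (4S)-4-(7-methoxy-2,2-dimethyl-2H-chromen-6-yl)pentan-2-one F2.
- Ethynylmagnesium bromide (THF, 0 °C) gives (5S)-5-(7-methoxy-2,2-dimethyl-2H-chromen-6-yl)-3-methylhex-1-yn-3-ol F3. Both carbinol epimers form, which does not matter.
- The conditions of step 7 with 16 give the benzofuranyl carbinol 1-{6-hydroxy-2-[(4S)-2-hydroxy-4-(7-methoxy-2,2-dimethyl-2H-chromen-6-yl)pentan-2-yl]-1-benzofuran-5-yl}ethan-1-one F4.
- Catalytic p-TsOH in toluene at 60 °C dehydrates F4 under thermodynamic control to the conjugated E-alkene 18.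
- In this line the stereocentre is never α to a carbonyl group.

Second is step 4. The formyl ylide is sluggish towards an α-branched aldehyde, DIBAL-H can over-reduce, and 11 can enolise and racemise while it waits. The fallback sets out from 10 and comes back at 14.
- Ester 10 is reduced as before, but 11 is worked up cold and treated at once with CBr4/PPh3 (CH2Cl2, 0 °C, minutes, non-basic Ramirez olefination). This gives 6-[(2S)-4,4-dibromobut-3-en-2-yl]-7-methoxy-2,2-dimethyl-2H-chromene F5.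
- Trans-selective Sonogashira coupling with trimethylsilylacetylene (Pd(PPh3)4, CuI, i-Pr2NH, toluene, rt) replaces only the bromide trans to the branched chain. This gives 6-[(2S,3Z)-4-bromo-6-(trimethylsilyl)hex-3-en-5-yn-2-yl]-7-methoxy-2,2-dimethyl-2H-chromene F6.
- Negishi methylation with retention (Me2Zn, Pd(Pt-Bu3)2, THF, rt) gives 7-methoxy-2,2-dimethyl-6-[(2S,3E)-4-methyl-6-(trimethylsilyl)hex-3-en-5-yn-2-yl]-2H-chromene F7.
- K2CO3/MeOH removes silicon to give 14.

Third is step 1. The bromine lowers the nucleophilicity of the phenol, so hydroxyalkylation may stall while prenal self-condenses. The fallback sets out from 1 and comes back at 5, passing through the same 4.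
- Phenol 1 is O-alkylated with 3-chloro-3-methylbut-1-yne (cat. CuCl2·2H2O, DBU, MeCN, 0 °C) to give 1-bromo-2-methoxy-4-[(2-methylbut-3-yn-2-yl)oxy]benzene F8.
- Heating in N,N-diethylaniline at 160 °C triggers the aromatic propargyl Claisen [3,3] rearrangement to 4-bromo-5-methoxy-2-(3-methylbuta-1,2-dien-1-yl)phenol F9.
- A [1,5]-H shift then gives 4, and oxa-6π closure gives 5.

**Further compounds**
F1 | step 3 | (3S)-3-(7-methoxy-2,2-dimethyl-2H-chromen-6-yl)butanoic acid | C[C@H](c1cc2C=CC(C)(C)Oc2cc1OC)CC(=O)O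
F2 | step 3 | (4S)-4-(7-methoxy-2,2-dimethyl-2H-chromen-6-yl)pentan-2-one | C[C@H](c1cc2C=CC(C)(C)Oc2cc1OC)CC(C)=O
F3 | step 3 | (5S)-5-(7-methoxy-2,2-dimethyl-2H-chromen-6-yl)-3-methylhex-1-yn-3-ol (C3 epimers) | C[C@H](c1cc2C=CC(C)(C)Oc2cc1OC)CC(C)(O)C#C
F4 | step 3 | 1-{6-hydroxy-2-[(4S)-2-hydroxy-4-(7-methoxy-2,2-dimethyl-2H-chromen-6-yl)pentan-2-yl]-1-benzofuran-5-yl}ethan-1-one (carbinol epimers) | C[C@H](c1cc2C=CC(C)(C)Oc2cc1OC)CC(C)(O)c1cc2cc(C(C)=O)c(O)cc2o1
F5 | step 4 | 6-[(2S)-4,4-dibromobut-3-en-2-yl]-7-methoxy-2,2-dimethyl-2H-chromene | C[C@H](c1cc2C=CC(C)(C)Oc2cc1OC)C=C(Br)Br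
F6 | step 4 | 6-[(2S,3Z)-4-bromo-6-(trimethylsilyl)hex-3-en-5-yn-2-yl]-7-methoxy-2,2-dimethyl-2H-chromene | C[C@H](c1cc2C=CC(C)(C)Oc2cc1OC)/C=C(\Br)C#C[Si](C)(C)C
F7 | step 4 | 7-methoxy-2,2-dimethyl-6-[(2S,3E)-4-methyl-6-(trimethylsilyl)hex-3-en-5-yn-2-yl]-2H-chromene | C[C@H](c1cc2C=CC(C)(C)Oc2cc1OC)/C=C(\C)C#C[Si](C)(C)C
F8 | step 1 | 1-bromo-2-methoxy-4-[(2-methylbut-3-yn-2-yl)oxy]benzene | COc1cc(OC(C)(C)C#C)ccc1Br
F9 | step 1 | 4-bromo-5-methoxy-2-(3-methylbuta-1,2-dien-1-yl)phenol | COc1cc(O)c(C=C=C(C)C)cc1Br
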